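**Retrosynthetic overview**

1. The target is a 1,16‑cyclo‑neoclerodane. The 7‑OAc comes from a 7‑ketone. Ring D comes from acylation of furan C13 by a C12 acid; the 10‑OH is then released by decarboxylative excision of a temporary C10–O–C21(=O)–C11 lactone (ring E).
2. Key disconnection (one pot, three rings): C9–C11, C5–C4 and C4=C3 from a p‑quinol bis‑ester. An O‑tethered malonate Michael addition gives ring E, a phosphonoacetate Michael addition gives ring A, and an intramolecular Horner–Wadsworth–Emmons olefination gives ring B.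
3. C1–C10 comes from a sparteine‑mediated Hoppe homoaldol addition of a 3‑(2‑furyl)allyl carbamate to a quinone monoketal. This sets C1 and C10 and carries C3 as a latent aldehyde.
4. Ring C comes from 4‑methoxy‑2,3‑dimethylphenol. Ring order: C → E + A + B → D (E then excised).

Assumption 1: atom labels C1–C20 follow neoclerodane numbering of the target (C10 carbinol, C18/C19 lactone, C12 ketone, C13–C16 furan); C21 is the extra lactone carbon later lost as CO2.

Assumption 2: (−)‑sparteine is taken to give the C1 configuration drawn; if the sense is opposite, the (+)‑sparteine surrogate is used.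

**Route**

Step 1
Reactants: 1 4-methoxy-2,3-dimethylphenol
Product: 2 6-(hydroxymethyl)-4-methoxy-2,3-dimethylphenol
Conditions: 37% aq. CH2O, NaOH (1 equiv), H2O, 25 °C; then AcOH
Reagents that add atoms: formaldehyde (C=O)
Why: Lederer–Manasse hydroxymethylation of the phenolate can only occur at the single free ortho position (para carries OMe) and installs C19.

Step 2
Reactants: 2 6-(hydroxymethyl)-4-methoxy-2,3-dimethylphenol
Product: 3 6-(hydroxymethyl)-4,4-dimethoxy-2,3-dimethylcyclohexa-2,5-dien-1-one
Conditions: PhI(OAc)2, MeOH, 0 °C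
Reagents that add atoms: methanol (CO)
Why: Oxidative dearomatisation of a p‑methoxyphenol with a hypervalent iodine reagent traps the phenoxenium ion with methanol at the para carbon, giving the quinone monoketal whose free carbonyl is the future C10.

Step 3
Reactants: 3 6-(hydroxymethyl)-4,4-dimethoxy-2,3-dimethylcyclohexa-2,5-dien-1-one; 4 2-(diethoxyphosphoryl)acetic acid
Product: 5 (3,3-dimethoxy-4,5-dimethyl-6-oxocyclohexa-1,4-dien-1-yl)methyl 2-(diethoxyphosphoryl)acetate
Conditions: DCC, DMAP (5 mol %), CH2Cl2, 0 °C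
Reagents that add atoms: none
Why: Steglich esterification of the only hydroxyl group places the C18/C4 phosphonoacetate tether on C19 before any stereocentre exists.

Step 4
Reactants: 6 (E)-3-(furan-2-yl)prop-2-enal
Product: 7 (E)-3-(furan-2-yl)prop-2-en-1-ol
Conditions: NaBH4, MeOH, 0 °C
Reagents that add atoms: none
Why: Borohydride 1,2‑reduction of the enal gives the allylic alcohol with the E double bond intact.

Step 5
Reactants: 7 (E)-3-(furan-2-yl)prop-2-en-1-ol; 8 N,N-diisopropylcarbamoyl chloride
Product: 9 (E)-3-(furan-2-yl)prop-2-en-1-yl N,N-diisopropylcarbamate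
Conditions: NaH, THF, 0 °C to rt
Reagents that add atoms: none
Why: O‑Carbamoylation of the alkoxide gives the Hoppe carbamate, whose carbonyl directs the later α‑lithiation.

Step 6
Reactants: 9 (E)-3-(furan-2-yl)prop-2-en-1-yl N,N-diisopropylcarbamate; 5 (3,3-dimethoxy-4,5-dimethyl-6-oxocyclohexa-1,4-dien-1-yl)methyl 2-(diethoxyphosphoryl)acetate
Product: 12 homoaldol adduct (C10 tertiary alcohol on the quinone monoketal; Z-enol carbamate; C1 R; C10 S), via lithiated carbamate 10 (not isolated), via allyltitanium reagent 11 (not isolated)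
Conditions: n-BuLi, (−)-sparteine, toluene, −78 °C; ClTi(OiPr)3, −78 °C; then 5, −78 to −40 °C; aq. NH4Cl
Reagents that add atoms: none
Why: Hoppe homoaldol reaction: sparteine‑controlled α‑lithiation, transmetalation to titanium with inversion and γ‑attack on the ketone through a Zimmerman–Traxler chair transfer chirality to C1 (R) and give the Z‑enol carbamate (latent C3 aldehyde), and C10 (S) is set by the ring arm with the bulkier CH2O‑ester group sitting equatorial (anti adduct); the non‑basic titanium reagent spares ester, ketal and phosphonate, and the minor C10 epimer is removed by chromatography.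

Step 7
Reactants: 12 homoaldol adduct; 13 3-(tert-butoxy)-3-oxopropanoic acid
Product: 14 tert-butyl malonate ester of 12 at the C10 oxygen (C1 and C10 unchanged)
Conditions: DCC, DMAP (cat.), CH2Cl2, 0 °C to rt
Reagents that add atoms: none
Why: Carbodiimide‑mediated acylation with a malonic half‑ester (a Steglich‑type esterification that works on hindered tertiary alcohols) puts on the C10 oxygen the unit that becomes C11 and C12.

Step 8
Reactants: 14 tert-butyl malonate ester of 12
Product: 15 p-quinol dienone bis-ester aldehyde (7-ketone; malonate on C10–O; phosphonoacetate on C19–O; free C3 aldehyde; C1 and C10 unchanged)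
Conditions: Hg(OAc)2 (5 mol %), MeSO3H (1.2 equiv), THF/H2O (4:1), 0 °C to rt
Reagents that add atoms: water (O)
Why: Acid hydrolysis opens the labile bis‑allylic dimethyl ketal to the cross‑conjugated dienone and mercury‑catalysed hydrolysis of the enol carbamate (the standard Hoppe unmasking) frees the C3 aldehyde, while the tert‑butyl ester, the quinol ester and both stereocentres are unaffected.

Step 9 (key step)
Reactants: 15 p-quinol dienone bis-ester aldehyde
Product: 18 tetracyclic bis-lactone (rings A, B, C and E; 3-ene; 7-ketone; CO2tBu on C11), via mono-Michael lactone 16 (not isolated), via phosphono bis-lactone 17 (not isolated)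
Conditions: Cs2CO3 (3 equiv), MeCN (0.005 M), 0 °C to rt
Reagents that add atoms: none
Why: Proposed new method: under carbonate base the C10–O‑tethered malonate adds 5‑exo to C9 on the face of the C10 oxygen (quaternary C9, ring E), the C19–O‑tethered phosphonoacetate adds 5‑exo to C5 on the same face, away from the C1 branch and the now axial 9‑methyl (quaternary C5, ring A), and the phosphonate anion then closes ring B on the C3 aldehyde by intramolecular Horner–Wadsworth–Emmons olefination (trans B/C fusion; C8 equilibrates to the equatorial methyl), the reversible malonate addition being funnelled to C9 once C5 is consumed; the closest known reactions are the telescoped intramolecular Michael/olefination of phosphonoacetates of 4‑hydroxycyclohexenones and the Michael cyclisation of p‑quinol malonates.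

Step 10
Reactants: 18 tetracyclic bis-lactone
Product: 21 bridged β-keto lactone (ring D closed; C12 ketone on furan C13; C11 still tied to the C10 oxygen through C21), via malonic half-acid 19 (not isolated), via mixed anhydride 20 (not isolated)
Conditions: TFA/CH2Cl2 (1:4), 0 °C; evaporate; TFAA (1.3 equiv), CH2Cl2, 0 °C to rt
Reagents that add atoms: none
Why: Acidolysis of the tert‑butyl ester and activation as the mixed trifluoroacetic anhydride trigger an intramolecular Friedel–Crafts acylation at furan C13, the only ring position the acyl group can reach, closing seven‑membered ring D; the epimerisable C11 funnels through the reactive epimer and no other stereocentre is touched.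

Step 11
Reactants: 21 bridged β-keto lactone
Product: 23 7,12-diketone with free 10-OH (rings A–D and furan complete), via seco hydroxy diacid 22 (not isolated)
Conditions: LiOH (5 equiv), THF/H2O, rt; then 2 M HCl, 50 °C
Reagents that add atoms: water (O)
Why: Saponification of the β‑keto lactone and acid‑induced decarboxylation of the β‑keto acid remove C21, free the 10‑OH and leave C11 as CH2, the butenolide opened by base recloses on acidification, and the only enolisable stereocentre (C8) stays in its equatorial thermodynamic configuration.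

Step 12
Reactants: 23 7,12-diketone
Product: 24 7-alcohol (7R; axial OH cis to C19 and C20)
Conditions: NaBH4, CeCl3·7H2O, MeOH, −78 °C
Reagents that add atoms: none
Why: Luche reduction is chemoselective for the cyclohexanone over the vinylogous‑ester‑like 3‑furyl ketone and the butenolide, and hydride enters C7 equatorially on the face of the 10‑OH because the axial C19 and C20 groups block the other face.

Step 13
Reactants: 24 7-alcohol
Product: 25 CNP0329797.2 (target)
Conditions: Ac2O, DMAP (cat.), pyridine, rt
Reagents that add atoms: acetic anhydride (CC(=O)OC(C)=O)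
Why: Nucleophile‑catalysed acetylation of the secondary 7‑OH, with the hindered tertiary 10‑OH inert, completes the target without changing any stereocentre.

**Compound list**

1 | 4-methoxy-2,3-dimethylphenol | COc1ccc(O)c(C)c1C | starting material
2 | 6-(hydroxymethyl)-4-methoxy-2,3-dimethylphenol | COc1cc(CO)c(O)c(C)c1C | intermediate
3 | 6-(hydroxymethyl)-4,4-dimethoxy-2,3-dimethylcyclohexa-2,5-dien-1-one | COC1(OC)C=C(CO)C(=O)C(C)=C1C | intermediate
4 | 2-(diethoxyphosphoryl)acetic acid | CCOP(=O)(CC(=O)O)OCC | starting material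
5 | (3,3-dimethoxy-4,5-dimethyl-6-oxocyclohexa-1,4-dien-1-yl)methyl 2-(diethoxyphosphoryl)acetate | CCOP(=O)(CC(=O)OCC1=CC(OC)(OC)C(C)=C(C)C1=O)OCC | intermediate
6 | (E)-3-(furan-2-yl)prop-2-enal | O=C/C=C/c1ccco1 | starting material
7 | (E)-3-(furan-2-yl)prop-2-en-1-ol | OC/C=C/c1ccco1 | intermediate
8 | N,N-diisopropylcarbamoyl chloride | CC(C)N(C(C)C)C(Cl)=O | starting material
9 | (E)-3-(furan-2-yl)prop-2-en-1-yl N,N-diisopropylcarbamate | CC(C)N(C(C)C)C(=O)OC/C=C/c1ccco1 | intermediate
10 | α-lithiated carbamate (sparteine complex; carbanion carbon = future C3) | [Li][C@@H](OC(=O)N(C(C)C)C(C)C)/C=C/c1ccco1 | intermediate (not isolated)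
11 | (E)-3-(furan-2-yl)-1-(triisopropoxytitanio)allyl N,N-diisopropylcarbamate (inverted relative to 10) | CC(C)O[Ti](OC(C)C)(OC(C)C)[C@H](OC(=O)N(C(C)C)C(C)C)/C=C/c1ccco1 | intermediate (not isolated)
12 | homoaldol adduct: quinone-monoketal C10 tertiary alcohol bearing the (Z)-3-(diisopropylcarbamoyloxy)-1-(furan-2-yl)prop-2-enyl chain; C1 R; C10 S | COC1(OC)C=C(COC(=O)CP(=O)(OCC)OCC)[C@](O)([C@@H](/C=C\OC(=O)N(C(C)C)C(C)C)c2ccco2)C(C)=C1C | intermediate
13 | 3-(tert-butoxy)-3-oxopropanoic acid (tert-butyl hydrogen malonate) | CC(C)(C)OC(=O)CC(=O)O | starting material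
14 | tert-butyl malonate ester of 12 at the C10 oxygen; C1 and C10 as in 12 | COC1(OC)C=C(COC(=O)CP(=O)(OCC)OCC)[C@](OC(=O)CC(=O)OC(C)(C)C)([C@@H](/C=C\OC(=O)N(C(C)C)C(C)C)c2ccco2)C(C)=C1C | intermediate
15 | p-quinol dienone: 7-ketone; C10 carries the malonate ester and the 1-(furan-2-yl)-3-oxopropyl chain; C19 carries the phosphonoacetate; C1 and C10 as in 12 | O=C1C=C(COC(=O)CP(=O)(OCC)OCC)[C@](OC(=O)CC(=O)OC(C)(C)C)([C@@H](CC=O)c2ccco2)C(C)=C1C | intermediate
16 | mono-Michael adduct: cis-fused γ-lactone ring E (C10–O–C21–C11–C9); quaternary C9; 8-methyl equatorial | O=C1C=C(COC(=O)CP(=O)(OCC)OCC)[C@]2(OC(=O)[C@H](C(=O)OC(C)(C)C)[C@@]2(C)[C@@H]1C)[C@@H](CC=O)c1ccco1 | intermediate (not isolated)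
17 | double Michael adduct: rings E and A; α-phosphono lactone at C4 (either epimer); free C3 aldehyde | O=C1C[C@]2(COC(=O)C2P(=O)(OCC)OCC)[C@]3(OC(=O)[C@H](C(=O)OC(C)(C)C)[C@@]3(C)[C@@H]1C)[C@@H](CC=O)c1ccco1 | intermediate (not isolated)
18 | cascade product: rings A, B, C, E; 3-ene; 7-ketone; CO2tBu on C11; C4 and C11 cis to the C10 oxygen; C19, 9-methyl and 1-H trans to it | O=C1C[C@@]23COC(=O)C2=CC[C@@H](c2ccco2)[C@@]34OC(=O)[C@H](C(=O)OC(C)(C)C)[C@@]4(C)[C@@H]1C | intermediate
19 | malonic half-acid of 18 (CO2H on C11) | O=C1C[C@@]23COC(=O)C2=CC[C@@H](c2ccco2)[C@@]34OC(=O)[C@H](C(=O)O)[C@@]4(C)[C@@H]1C | intermediate (not isolated)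
20 | mixed trifluoroacetic anhydride of 19 | O=C1C[C@@]23COC(=O)C2=CC[C@@H](c2ccco2)[C@@]34OC(=O)[C@H](C(=O)OC(=O)C(F)(F)F)[C@@]4(C)[C@@H]1C | intermediate (not isolated)
21 | bridged β-keto lactone: ring D closed (C12 ketone on furan C13); C11 linked to the C10 oxygen through C21(=O) | O=C1C[C@@]23COC(=O)C2=CC[C@H]2c4occc4C(=O)[C@@H]5[C@@](C)([C@@H]1C)[C@@]23OC5=O | intermediate
22 | seco hydroxy diacid: both lactones opened (C19 OH, C18 acid, 10-OH, C11 CO2H) | O=C1C[C@@]2(CO)C(C(=O)O)=CC[C@H]3c4occc4C(=O)[C@@H](C(=O)O)[C@@](C)([C@@H]1C)[C@]23O | intermediate (not isolated)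
23 | 7-deacetoxy-7-oxo compound (7,12-diketone; 10-OH free; stereocentres as in target) | O=C1C[C@@]23COC(=O)C2=CC[C@H]2c4occc4C(=O)C[C@@](C)([C@@H]1C)[C@@]23O | intermediate
24 | 7-deacetyl target (7R alcohol) | O[C@@H]1C[C@@]23COC(=O)C2=CC[C@H]2c4occc4C(=O)C[C@@](C)([C@@H]1C)[C@@]23O | intermediate
25 | CNP0329797.2: (1R,5S,7R,8S,9S,10S)-7-acetoxy-10-hydroxy-12-oxo-15,16-epoxy-1,16-cyclo-neocleroda-3,13(16),14-trien-18,19-olide | CC(=O)O[C@@H]1C[C@@]23COC(=O)C2=CC[C@H]2c4occc4C(=O)C[C@@](C)([C@@H]1C)[C@@]23O | target

**Step count**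

Total: 13 steps. Longest linear sequence: 11 (steps 1–3, then 6–13).

**Steps most likely to fail, with fallbacks**

Step 6 (homoaldol addition to a hindered, pseudo‑symmetric dienone: reactivity and C10 diastereocontrol are uncertain). The fallback sets out from 7 and 5 and comes back at 15. Alcohol 7 is borylated ([Pd(MeCN)4](BF4)2 cat., B2pin2, DMSO/MeOH) to the allylboronate F1. F1 adds to ketone 5 under 3,3'-dibromo-BINOL catalysis (the enantiomer that gives the C10 configuration of 12), so the carbonyl face is chosen by the catalyst and the chair transition state gives the anti homoallylic alcohol F2. DCC acylation with 13 gives the malonate F3. Aldehyde‑selective Wacker oxidation of the vinyl group (PdCl2(PhCN)2, CuCl2, AgNO2, O2, t‑BuOH/MeNO2) gives the aldehyde ketal F4, and aqueous AcOH hydrolyses the ketal to 15.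

Step 9 (the three‑ring cascade: the free aldehyde may interfere with the two Michael additions). The fallback sets out from 14 and comes back at 17, which then closes to 18. Aqueous AcOH/THF hydrolyses only the bis‑allylic ketal and gives the dienone enol carbamate F5. Cs2CO3 in MeCN then effects both Michael additions with the aldehyde still masked, giving the isolable bis‑lactone phosphonate F6. Hg(OAc)2/MeSO3H in wet THF liberates aldehyde 17, and a separate Cs2CO3 Horner–Wadsworth–Emmons step closes ring B to 18.

Step 10 (Friedel–Crafts closure of ring D: TFAA may instead trifluoroacetylate the free furan α‑position). The fallback sets out from 19, isolated after the TFA treatment of 18, and comes back at 21. Acid 19 is converted (NH3, DCC, HOBt) into the primary amide F7 and dehydrated (TFAA, pyridine) to the nitrile F8. An intramolecular Houben–Hoesch reaction (TfOH, CH2Cl2; then H2O) lets the nitrilium ion acylate furan C13, and hydrolysis of the ketiminium salt gives 21.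

**Further compounds**

F1 | step 6 | (E)-2-[3-(furan-2-yl)allyl]-4,4,5,5-tetramethyl-1,3,2-dioxaborolane | CC1(C)OB(C/C=C/c2ccco2)OC1(C)C
F2 | step 6 | homoallylic alcohol (vinyl analogue of 12; C1 and C10 as in 12) | COC1(OC)C=C(COC(=O)CP(=O)(OCC)OCC)[C@](O)([C@@H](C=C)c2ccco2)C(C)=C1C
F3 | step 6 | tert-butyl malonate ester of F2 | COC1(OC)C=C(COC(=O)CP(=O)(OCC)OCC)[C@](OC(=O)CC(=O)OC(C)(C)C)([C@@H](C=C)c2ccco2)C(C)=C1C
F4 | step 6 | aldehyde ketal (7-dimethyl ketal of 15) | COC1(OC)C=C(COC(=O)CP(=O)(OCC)OCC)[C@](OC(=O)CC(=O)OC(C)(C)C)([C@@H](CC=O)c2ccco2)C(C)=C1C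
F5 | step 9 | dienone enol carbamate (7-ketone of 14) | O=C1C=C(COC(=O)CP(=O)(OCC)OCC)[C@](OC(=O)CC(=O)OC(C)(C)C)([C@@H](/C=C\OC(=O)N(C(C)C)C(C)C)c2ccco2)C(C)=C1C
F6 | step 9 | bis-lactone phosphonate with Z-enol carbamate (masked 17) | O=C1C[C@]2(COC(=O)C2P(=O)(OCC)OCC)[C@]3(OC(=O)[C@H](C(=O)OC(C)(C)C)[C@@]3(C)[C@@H]1C)[C@@H](/C=C\OC(=O)N(C(C)C)C(C)C)c1ccco1
F7 | step 10 | primary amide of 19 | O=C1C[C@@]23COC(=O)C2=CC[C@@H](c2ccco2)[C@@]34OC(=O)[C@H](C(N)=O)[C@@]4(C)[C@@H]1C
F8 | step 10 | nitrile from F7 | O=C1C[C@@]23COC(=O)C2=CC[C@@H](c2ccco2)[C@@]34OC(=O)[C@H](C#N)[C@@]4(C)[C@@H]1C
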